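Conventions used below: the 3-deoxyflavan unit has rings A (benzo), C (pyran) and B (2-aryl) with unprimed locants; the gallocatechin unit has rings D (benzo), F (pyran) and E (trioxygenated aryl) with primed locants. "Hexa-O-benzylgallocatechin-8-yl" means (2R,3S)-3,5,7-tris(benzyloxy)-2-[3,4,5-tris(benzyloxy)phenyl]chroman-8-yl.

## The problem

The target joins two flavan units through one carbon–carbon bond. C4 of a 3-deoxyflavan (hydroxyls at C7 and at the para position of ring B) is bonded to C8' of (+)-gallocatechin, so C4 is a diarylmethine flanked on ring D by O1' and the C7' oxygen. There are four stereocentres: C2 (S) and C4 (R), trans across ring C, and C2' (R) and C3' (S), trans on ring F. The two pairs lie on opposite sides of the freely rotating C4–C8' bond, so the gallocatechin centres cannot be relied on to steer C4. C4 must therefore be set by a reagent, whereas C2 stands 1,3 to C4 inside ring C and can be relayed from it; the C2'/C3' pair with its whole oxygenation pattern can be bought from the chiral pool. Several groups rule out harsh acid, base or oxidants late in the route: seven phenolic hydroxyls (three on the easily autoxidised pyrogallol ring E), the benzylic ethers C2–O1 and C2'–O1' (ring opening, epimerisation, over-hydrogenolysis), and the electron-rich diarylmethine bond C4–C8' (acid-induced retro-Friedel–Crafts cleavage). The feature that opens the structure is where C4 sits on ring A: it is attached at C4a, ortho to O1 and para to the C7 oxygen, which is where a 3-alkoxyphenol reacts as a carbon nucleophile. C2, three atoms further on and bound to O1, can begin as an aldehyde carbon, so ring C is the sum of a resorcinol monoether and a three-carbon enal on C8' of ring D.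

## Retrosynthesis

**17 ⇒ 16.** No skeletal bond is cut; the eight hydroxyls of target 17 are masked as benzyl ethers in 16. Benzyl is the one group that survives carbonate and hydride bases, an aryllithium, amine catalysis and a short exposure to a Lewis acid, and then leaves in a single neutral hydrogenolysis. Methyl ethers would need a boron halide, which threatens the C4–C8' bond, and silyl ethers would not pass the organolithium and Lewis acid steps. The forward reaction must cleave eight benzylic C–O bonds without opening the two cyclic benzylic ethers.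

**16 ⇒ 13 + 15 (15 ⇐ 14).** The bond from C2 to ring B is cut, giving the ring C oxocarbenium ion (as its anomeric acetate 13) and an aryl nucleophile, the trifluoroborate 15, made in one step from boronic acid 14. The neighbouring cut, O1–C2 (ring closure of a diol by displacement), would need a separately controlled carbinol centre. Cutting C2–aryl lets the existing C4 centre direct the newcomer to the opposite face and asks only for a lactol-level precursor. The forward step must transfer the aryl group through its boron-bearing carbon, trans to the C4 substituent, under acid mild enough for the diarylmethine.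

**13 ⇒ 12 ⇒ 9 + 10.** Acetate 13 is the acylated lactol 12. In 12 the bonds C4–C4a and O1–C2 are cut together, which removes ring C and the C4 stereocentre and leaves the ring D enal 9 and commercial 3-(benzyloxy)phenol 10. The classical alternative, cutting C4–C8' (flavan-4-yl cation plus ring D as nucleophile), would need a 4-functionalised 3-deoxyflavan, would face C6'/C8' regiochemistry and would leave C4 to substrate control. Cutting on the ring A side puts C4 under catalyst control and uses a purchasable phenol. Enal 9 contains all of gallocatechin plus three carbons and has no stereocentre of its own to build. The forward reaction must deliver face selection at the β-carbon, attack through the carbon ortho to the phenolic hydroxyl, and enough reactivity from a donor-rich, crowded enal.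

**9 ⇒ 6.** The bond from C8' to the enal β-carbon is cut into an aryl anion at C8' (from bromide 6) and a three-carbon enal cation equivalent (a vinylogous formamide). This is one step shorter than formylation followed by two-carbon olefination, and it avoids a Heck reaction on a doubly ortho-substituted, electron-rich aryl bromide. The forward step needs clean bromine–lithium exchange in the presence of six benzyl ethers and E geometry in the enal.

**6 ⇒ 5 ⇒ 4.** The C8'–Br bond is cut back to hexa-O-benzylgallocatechin 5, relying on the higher reactivity of C8' over C6' in 5,7-dialkoxyflavans. Compound 5 is the 3'-O-benzyl ether of pentabenzyl ether 4; the secondary hydroxyl is capped before the organolithium step.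

**4 ⇒ 3 ⇒ 2 ⇒ 1.** Reintroducing oxygen at C4' leads through diol 3 and ketone 2 to (+)-dihydromyricetin 1, an inexpensive natural product that carries the C2'/C3' centres in the right absolute and trans relative configuration and all six oxygens of the lower unit. Gallocatechin itself is far more costly, and building ring F from scratch would mean two more stereocentres to control. The forward sequence must benzylate five phenols without base-induced epimerisation, then remove the carbonyl oxygen by reduction and ionic hydrogenation without touching C2' and C3'.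

## Roads not taken

**Alternative 1:** Cut O1'–C2' and C3'–C4' of ring F. In the forward sense the ortho-hydroxybenzyl alcohol A2 (the finished upper flavan carrying a phloroglucinol-type ring D) is heated to give the ortho-quinone methide A3, which adds to the E-enol acetate A4 in a hetero-Diels–Alder reaction to give A1, the heptabenzyl ether 3'-acetate of the target. The merits are real: two bonds, one ring and both ring F stereocentres form in one step, the trans relationship follows from the E-alkene, and the C3' oxygen arrives in place. For this target there are three weak points.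
- Nothing differentiates the two faces of the heterodiene in A3: the only stereocentres, C2 and C4, are on the far side of the C4–C8' bond, so both trans-configured ring F series should form.
- A4 carries donors at both ends of its double bond, and the required orientation (quinone methide oxygen to the aryl-bearing carbon) needs the aryl group to outweigh the acetoxy group, although its para oxygen is flanked by two ortho benzyloxy groups.
- The C4 diarylmethine still has to be made in enantiopure form before A2 exists, so the central problem is only moved.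

In bond economy for ring F this route is better than the chosen plan. Against that, the chosen plan does not build ring F at all: its two stereocentres come with compound 1, and the only centre that needs asymmetric induction is C4.

**Alternative 2:** Cut O1–C8a. The 3-arylindanone A6 is oxidised with a peracid in a Baeyer–Villiger reaction; the ring A carbon migrates to oxygen and the five-membered ring expands to the dihydrocoumarin A5. This route is better in two respects: the substitution pattern of ring A is fixed in A6, so no ortho/para question arises, and the oxidation cannot touch C4. Its weak points are as follows.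
- A peracid meets seven benzyloxy-substituted arene positions, with rings D and E especially prone to oxidation.
- The migrating carbon is meta to its benzyloxy group and gains no special migratory aptitude.
- A6 must already contain the C4 stereocentre, so a hindered C–C bond to C8' with asymmetric control is still required earlier.
- A5 lies one oxidation level above the lactol and costs an extra reduction.

The chosen plan has to accept the regiochemical risk on phenol 10. In return it makes both ring C bonds in one catalytic operation from a commercial phenol, at the lactol oxidation level, with no oxidant near the electron-rich rings.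

**Alternative 3:** Cut C4'–C4a' of ring F. The epoxy ether A8 (ring D oxygen bound to the future C2', terminal epoxide at C3'–C4') is ionised in hexafluoroisopropanol or with AuCl3/AgOTf; ring D attacks the terminal epoxide carbon in a 6-endo opening and gives A7, the heptabenzyl ether with a free C3' hydroxyl. The step is stereospecific (C2' and C3' are not touched), uses the high nucleophilicity of ring D, and frees the C3' hydroxyl without a protecting group, which is slightly better than carrying a 3'-O-benzyl ether. The weak points lie before and around it. Both ring F centres must be made by asymmetric synthesis. The ether bond of A8 has to be formed at an electron-rich benzylic carbon with a phenol oxygen crowded by the C8' substituent, where inversion is likely to leak into ionisation. The cationic cyclisation runs on the complete, acid-sensitive skeleton, with 5-exo opening as a competitor. If compound 1 were not available in the right configuration this would be the more attractive way to ring F. As it is, the chosen plan takes ring F ready-made and spends its one difficult step on C4.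

Key step: step 7

Assumption on stereochemistry: the (S)-configured diarylprolinol silyl ether is taken to expose the face of the iminium ion given by the usual shielding model, which for the substituent priorities at C4 corresponds to 4R; if the enal's remote centres reversed this sense, the enantiomeric catalyst would be used.

## Route

Step 1
Reactants: 1 (+)-dihydromyricetin
Product: 2 (2R,3R)-5,7-bis(benzyloxy)-3-hydroxy-2-[3,4,5-tris(benzyloxy)phenyl]chroman-4-one
Conditions: BnBr, K2CO3, DMF, rt, argon
Reagents that add atoms: benzyl bromide, BrCc1ccccc1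
Why: Williamson etherification of the five phenols under carbonate conditions that leave the secondary C3' hydroxyl untouched; the hydrogen-bonded C5' hydroxyl reacts last and needs the excess of halide. Room temperature and exclusion of air should preserve the 2,3-trans centres and the pyrogallol ring.

Step 2
Reactants: 2 (2R,3R)-5,7-bis(benzyloxy)-3-hydroxy-2-[3,4,5-tris(benzyloxy)phenyl]chroman-4-one
Product: 3 (2R,3S,4R)-5,7-bis(benzyloxy)-2-[3,4,5-tris(benzyloxy)phenyl]chromane-3,4-diol (main epimer; the 4S epimer is carried along)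
Conditions: NaBH4, THF/EtOH, 0 °C
Reagents that add atoms: none
Why: Borohydride reduction of the aryl ketone, expected to give mainly the 3,4-trans diol; the C4' configuration is irrelevant because that carbon becomes a methylene group in step 3.

Step 3
Reactants: 3 (2R,3S,4R)-5,7-bis(benzyloxy)-2-[3,4,5-tris(benzyloxy)phenyl]chromane-3,4-diol
Product: 4 (2R,3S)-5,7-bis(benzyloxy)-2-[3,4,5-tris(benzyloxy)phenyl]chroman-3-ol (penta-O-benzylgallocatechin)
Conditions: Et3SiH, CF3CO2H, CH2Cl2, −20 → 0 °C
Reagents that add atoms: none
Why: Ionic hydrogenation: acid ionises the benzylic C4' hydroxyl to a cation stabilised by the C5' and C7' ether oxygens and the silane traps it; C2' and C3' take no part, so the 2R,3S-trans arrangement of gallocatechin should result.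

Step 4
Reactants: 4 (2R,3S)-5,7-bis(benzyloxy)-2-[3,4,5-tris(benzyloxy)phenyl]chroman-3-ol
Product: 5 (2R,3S)-3,5,7-tris(benzyloxy)-2-[3,4,5-tris(benzyloxy)phenyl]chromane (hexa-O-benzylgallocatechin)
Conditions: NaH, BnBr, n-Bu4NI (cat.), DMF, 0 °C → rt
Reagents that add atoms: benzyl bromide, BrCc1ccccc1
Why: Williamson etherification of the secondary alcohol through its sodium alkoxide; with every phenol capped there is no quinone methide pathway for epimerisation at C2'.

Step 5
Reactants: 5 hexa-O-benzylgallocatechin
Product: 6 (2R,3S)-3,5,7-tris(benzyloxy)-8-bromo-2-[3,4,5-tris(benzyloxy)phenyl]chromane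
Conditions: NBS, CH2Cl2, −40 → 0 °C
Reagents that add atoms: N-bromosuccinimide, O=C1CCC(=O)N1Br
Why: Electrophilic aromatic bromination; in 5,7-dialkoxyflavans C8' is the more reactive of the two free ring D positions, and one equivalent of reagent at low temperature should spare C6' and ring E.

Step 6
Reactants: 6 (2R,3S)-3,5,7-tris(benzyloxy)-8-bromo-2-[3,4,5-tris(benzyloxy)phenyl]chromane
Product: 9 (E)-3-(hexa-O-benzylgallocatechin-8-yl)prop-2-enal, via 8-lithio arene 7 (not isolated), via lithium aminoallyl alkoxide 8 (not isolated)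
Conditions: n-BuLi, THF, −78 °C; (E)-Me2NCH=CHCHO, −78 → 0 °C; then 1 M HCl, 0 °C
Reagents that add atoms: (E)-3-(dimethylamino)acrolein, CN(C)/C=C/C=O
Why: Bromine–lithium exchange gives aryllithium 7, which adds to the carbonyl group of the vinylogous formamide to give 8; acid then expels water and hydrolyses the conjugated iminium ion (vinylogous formylation), leaving the thermodynamically preferred E-enal.

Step 7
Reactants: 9 (E)-3-(hexa-O-benzylgallocatechin-8-yl)prop-2-enal; 10 3-(benzyloxy)phenol
Product: 12 (4R)-7-(benzyloxy)-4-(hexa-O-benzylgallocatechin-8-yl)chroman-2-ol (C2 epimers), via open-chain hydroxy aldehyde 11 (not isolated)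
Conditions: (S)-2-[diphenyl(trimethylsilyloxy)methyl]pyrrolidine (20 mol %), PhCO2H (20 mol %), 10 (3 equiv), toluene, rt → 40 °C
Reagents that add atoms: none
Why: Condensation of enal 9 with the (S)-configured secondary amine, assisted by benzoic acid, gives the E,s-trans iminium ion, in which the diphenyl(trimethylsilyloxy)methyl group covers one face of the β-carbon. Phenol 10 attacks the open face through the carbon ortho to its hydroxyl and para to the benzyloxy group in a Friedel–Crafts-type conjugate addition that forms C4–C4a; rearomatisation and hydrolysis of the enamine release aldehyde 11 and the catalyst. The neighbouring phenolic oxygen then adds to the aldehyde in a 6-exo-trig hemiacetalisation that forms O1–C2, closes ring C as lactol 12 and pulls the sequence forward. The closest known reaction type is the diarylprolinol silyl ether-catalysed Friedel–Crafts alkylation–hemiacetalisation of naphthols and electron-rich phenols with β-aryl enals to give 4-arylchroman-2-ols. C4 is set by the catalyst: by the usual shielding model the (S)-amine exposes the face that gives 4R, and the remote gallocatechin centres should have little influence. The lactol centre forms as a mixture, which is harmless because it becomes trigonal in step 10. The step needs ortho rather than para attack relative to the hydroxyl: hydrogen bonding of the hydroxyl to the carboxylate directs the electrophile to the ortho carbon, the carbon between the two oxygens is too crowded, and only the ortho adduct is drained as a lactol.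

Step 8
Reactants: 12 (4R)-7-(benzyloxy)-4-(hexa-O-benzylgallocatechin-8-yl)chroman-2-ol
Product: 13 (4R)-7-(benzyloxy)-4-(hexa-O-benzylgallocatechin-8-yl)chroman-2-yl acetate (C2 epimers)
Conditions: Ac2O, pyridine, DMAP (cat.), CH2Cl2, 0 °C → rt
Reagents that add atoms: acetic anhydride, CC(=O)OC(C)=O
Why: Acylation of the hemiacetal hydroxyl with nucleophilic catalysis turns it into a leaving group; 12 has no other free hydroxyl.

Step 9
Reactants: 14 4-(benzyloxy)phenylboronic acid
Product: 15 potassium [4-(benzyloxy)phenyl]trifluoroborate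
Conditions: KHF2, MeOH/H2O, rt
Reagents that add atoms: potassium hydrogen difluoride, [K+].[F-].F
Why: Standard fluoride exchange of a boronic acid to its air-stable trifluoroborate salt.

Step 10
Reactants: 13 (4R)-7-(benzyloxy)-4-(hexa-O-benzylgallocatechin-8-yl)chroman-2-yl acetate; 15 potassium [4-(benzyloxy)phenyl]trifluoroborate
Product: 16 (2S,4R)-7-(benzyloxy)-2-[4-(benzyloxy)phenyl]-4-(hexa-O-benzylgallocatechin-8-yl)chromane (octa-O-benzyl ether of the target)
Conditions: BF3·OEt2 (3 equiv), MeCN/CH2Cl2, −30 → 0 °C
Reagents that add atoms: none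
Why: BF3·OEt2 ionises the anomeric acetate to the ring C oxocarbenium ion and converts 15 into the aryldifluoroborane, which delivers its aryl group through the boron-bearing carbon (Lewis acid-promoted trifluoroborate–acetal coupling). The C4 aryl group, 1,3 to the cationic carbon, blocks its own face of the half-chair, so the nucleophile should enter anti and give the 2,4-trans (2S) chroman under kinetic control.

Step 11
Reactants: 16 octa-O-benzyl ether of the target
Product: 17 (2R,3S)-8-[(2S,4R)-7-hydroxy-2-(4-hydroxyphenyl)chroman-4-yl]-2-(3,4,5-trihydroxyphenyl)chromane-3,5,7-triol (target)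
Conditions: H2 (1 atm), Pd(OH)2/C, THF/MeOH, rt
Reagents that add atoms: none
Why: Heterogeneous hydrogenolysis cleaves all eight benzyl ethers in one neutral operation; the cyclic benzylic ethers C2–O1 and C2'–O1' react much more slowly and no stereocentre is touched.

## Compound list

1 | (+)-dihydromyricetin, (2R,3R)-3,5,7-trihydroxy-2-(3,4,5-trihydroxyphenyl)chroman-4-one | O=C1c2c(O)cc(O)cc2O[C@H](c2cc(O)c(O)c(O)c2)[C@H]1O | starting material
2 | (2R,3R)-5,7-bis(benzyloxy)-3-hydroxy-2-[3,4,5-tris(benzyloxy)phenyl]chroman-4-one | O=C1c2c(OCc3ccccc3)cc(OCc3ccccc3)cc2O[C@H](c2cc(OCc3ccccc3)c(OCc3ccccc3)c(OCc3ccccc3)c2)[C@H]1O | intermediate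
3 | (2R,3S,4R)-5,7-bis(benzyloxy)-2-[3,4,5-tris(benzyloxy)phenyl]chromane-3,4-diol (main epimer, 4S epimer carried along) | O[C@@H]1c2c(OCc3ccccc3)cc(OCc3ccccc3)cc2O[C@H](c2cc(OCc3ccccc3)c(OCc3ccccc3)c(OCc3ccccc3)c2)[C@H]1O | intermediate
4 | (2R,3S)-5,7-bis(benzyloxy)-2-[3,4,5-tris(benzyloxy)phenyl]chroman-3-ol | c1c(OCc3ccccc3)cc(OCc3ccccc3)c2c1O[C@H](c1cc(OCc3ccccc3)c(OCc3ccccc3)c(OCc3ccccc3)c1)[C@@H](O)C2 | intermediate
5 | (2R,3S)-3,5,7-tris(benzyloxy)-2-[3,4,5-tris(benzyloxy)phenyl]chromane (hexa-O-benzylgallocatechin) | c1c(OCc3ccccc3)cc(OCc3ccccc3)c2c1O[C@H](c1cc(OCc3ccccc3)c(OCc3ccccc3)c(OCc3ccccc3)c1)[C@@H](OCc1ccccc1)C2 | intermediate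
6 | (2R,3S)-3,5,7-tris(benzyloxy)-8-bromo-2-[3,4,5-tris(benzyloxy)phenyl]chromane | Brc1c(OCc3ccccc3)cc(OCc3ccccc3)c2c1O[C@H](c1cc(OCc3ccccc3)c(OCc3ccccc3)c(OCc3ccccc3)c1)[C@@H](OCc1ccccc1)C2 | intermediate
7 | (hexa-O-benzylgallocatechin-8-yl)lithium, formed in the flask | [Li]c1c(OCc3ccccc3)cc(OCc3ccccc3)c2c1O[C@H](c1cc(OCc3ccccc3)c(OCc3ccccc3)c(OCc3ccccc3)c1)[C@@H](OCc1ccccc1)C2 | intermediate
8 | lithium (E)-3-(dimethylamino)-1-(hexa-O-benzylgallocatechin-8-yl)prop-2-en-1-olate (carbinol epimers), formed in the flask | CN(C)/C=C/C(O[Li])c1c(OCc3ccccc3)cc(OCc3ccccc3)c2c1O[C@H](c1cc(OCc3ccccc3)c(OCc3ccccc3)c(OCc3ccccc3)c1)[C@@H](OCc1ccccc1)C2 | intermediate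
9 | (E)-3-(hexa-O-benzylgallocatechin-8-yl)prop-2-enal | O=C/C=C/c1c(OCc3ccccc3)cc(OCc3ccccc3)c2c1O[C@H](c1cc(OCc3ccccc3)c(OCc3ccccc3)c(OCc3ccccc3)c1)[C@@H](OCc1ccccc1)C2 | intermediate
10 | 3-(benzyloxy)phenol | Oc1cccc(OCc2ccccc2)c1 | starting material
11 | (3R)-3-[4-(benzyloxy)-2-hydroxyphenyl]-3-(hexa-O-benzylgallocatechin-8-yl)propanal, formed in the flask | O=CC[C@@H](c1c(OCc3ccccc3)cc(OCc3ccccc3)c2c1O[C@H](c1cc(OCc3ccccc3)c(OCc3ccccc3)c(OCc3ccccc3)c1)[C@@H](OCc1ccccc1)C2)c1ccc(OCc2ccccc2)cc1O | intermediate
12 | (4R)-7-(benzyloxy)-4-(hexa-O-benzylgallocatechin-8-yl)chroman-2-ol (C2 epimers) | OC1C[C@@H](c3c(OCc5ccccc5)cc(OCc5ccccc5)c4c3O[C@H](c3cc(OCc5ccccc5)c(OCc5ccccc5)c(OCc5ccccc5)c3)[C@@H](OCc3ccccc3)C4)c2ccc(OCc5ccccc5)cc2O1 | intermediate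
13 | (4R)-7-(benzyloxy)-4-(hexa-O-benzylgallocatechin-8-yl)chroman-2-yl acetate (C2 epimers) | CC(=O)OC1C[C@@H](c3c(OCc5ccccc5)cc(OCc5ccccc5)c4c3O[C@H](c3cc(OCc5ccccc5)c(OCc5ccccc5)c(OCc5ccccc5)c3)[C@@H](OCc3ccccc3)C4)c2ccc(OCc5ccccc5)cc2O1 | intermediate
14 | 4-(benzyloxy)phenylboronic acid | OB(O)c1ccc(OCc2ccccc2)cc1 | starting material
15 | potassium [4-(benzyloxy)phenyl]trifluoroborate | [K+].F[B-](F)(F)c1ccc(OCc2ccccc2)cc1 | intermediate
16 | (2S,4R)-7-(benzyloxy)-2-[4-(benzyloxy)phenyl]-4-(hexa-O-benzylgallocatechin-8-yl)chromane | C(c1ccccc1)Oc1ccc([C@@H]2C[C@@H](c3c(OCc5ccccc5)cc(OCc5ccccc5)c4c3O[C@H](c3cc(OCc5ccccc5)c(OCc5ccccc5)c(OCc5ccccc5)c3)[C@@H](OCc3ccccc3)C4)c3ccc(OCc4ccccc4)cc3O2)cc1 | intermediate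
17 | (2R,3S)-8-[(2S,4R)-7-hydroxy-2-(4-hydroxyphenyl)chroman-4-yl]-2-(3,4,5-trihydroxyphenyl)chromane-3,5,7-triol | Oc1ccc([C@@H]2C[C@@H](c3c(O)cc(O)c4c3O[C@H](c3cc(O)c(O)c(O)c3)[C@@H](O)C4)c3ccc(O)cc3O2)cc1 | target

## Step count and risks

Total step count: 11. Longest linear sequence: 10 steps (steps 1–8, 10 and 11, from 1); step 9 is a one-step side branch.

**Step 7 (key step).** The most likely failure is stalling of the conjugate addition: the iminium ion of 9 is deactivated by three oxygen donors and crowded by two ortho substituents, and 10 is only a moderate carbon nucleophile. Behind that come attack through the carbon para to the hydroxyl, which cannot close to a lactol, and weaker face discrimination if the twisted aryl group disturbs the iminium geometry. The fallback sets out from enal 9 and returns at lactol 12; it turns the donor-rich aryl group into an advantage.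
- Pinnick oxidation of 9 (NaClO2, NaH2PO4, 2-methylbut-2-ene) should give (E)-3-(hexa-O-benzylgallocatechin-8-yl)prop-2-enoic acid F1.
- Hydroarylation–lactonisation of F1 with 10, mediated by CF3CO2H and proceeding through the stabilised benzylic cation, should give (4R)-7-(benzyloxy)-4-(hexa-O-benzylgallocatechin-8-yl)-3,4-dihydrocoumarin F2 together with its (4S) epimer F3.
- F2 and F3 are diastereomers because of the gallocatechin centres and would be separated by chromatography.
- Reduction of F2 with diisobutylaluminium hydride at −78 °C leads to 12.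

**Step 10.** Three things may go wrong: loss of the 2,4-trans preference through reversible Lewis acid opening of the new C2–O1 bond (a 4-alkoxybenzyl cation is easily formed), proton loss from C3 of the oxocarbenium ion to the enol ether if aryl transfer is slow, and acid cleavage of the C4–C8' bond. The fallback sets out from lactol 12 and returns at 16; it sets C2 by reagent control.
- Addition of commercial 4-(benzyloxy)phenylmagnesium bromide to 12 should give 1-[4-(benzyloxy)phenyl]-3-[4-(benzyloxy)-2-hydroxyphenyl]-3-(hexa-O-benzylgallocatechin-8-yl)propan-1-ol F4 as carbinol epimers.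
- Oxidation of the benzylic alcohol with MnO2 gives the aryl ketone F5.
- Corey–Bakshi–Shibata reduction with (S)-2-methyl-CBS-oxazaborolidine and BH3·SMe2 gives the (1R)-carbinol F6.
- Mitsunobu ring closure (PPh3, diisopropyl azodicarboxylate) by the phenol oxygen with inversion gives 16.

**Step 6.** Protonation of the hindered aryllithium before it adds, or incomplete collapse of the adduct to the enal, would lower the throughput. The fallback sets out from bromide 6 and returns at 9.
- Lithiation and quenching with DMF gives hexa-O-benzylgallocatechin-8-carbaldehyde F7.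
- Horner–Wadsworth–Emmons olefination with triethyl phosphonoacetate and NaH gives the ethyl (E)-propenoate F8.
- Reduction with diisobutylaluminium hydride gives the (E)-allylic alcohol F9.
- Oxidation with MnO2 gives 9.

**Step 1.** Base-induced ring opening and epimerisation of the dihydroflavonol, autoxidation of the pyrogallol ring, and incomplete alkylation of the hydrogen-bonded C5' hydroxyl are the concerns. The fallback sets out from 1 and returns at 5 in the same number of steps; it keeps the ketone away from forcing base.
- Benzylation of only the four unchelated phenols (BnBr, K2CO3, acetone, rt) gives 7,3',4',5'-tetra-O-benzyldihydromyricetin F10.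
- Reduction with NaBH4 gives the corresponding 3,4-diol F11.
- Ionic hydrogenation (Et3SiH, CF3CO2H) gives 7,3',4',5'-tetra-O-benzylgallocatechin F12.
- NaH and BnBr then benzylate the C5' and C3' hydroxyls together, giving 5.

**Step 11.** Incomplete removal of eight benzyl groups, slow hydrogenolytic opening of the cyclic benzylic ethers on prolonged exposure, and air oxidation of the free pyrogallol during isolation are possible. The fallback sets out from 16 and returns at 17 without a new intermediate: Lewis acid debenzylation with BCl3 and pentamethylbenzene as cation scavenger at −78 °C, followed by work-up under argon.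

## Further compounds

F1 | step 7 | (E)-3-(hexa-O-benzylgallocatechin-8-yl)prop-2-enoic acid | OC(=O)/C=C/c1c(OCc3ccccc3)cc(OCc3ccccc3)c2c1O[C@H](c1cc(OCc3ccccc3)c(OCc3ccccc3)c(OCc3ccccc3)c1)[C@@H](OCc1ccccc1)C2
F2 | step 7 | (4R)-7-(benzyloxy)-4-(hexa-O-benzylgallocatechin-8-yl)-3,4-dihydrocoumarin | O=C1C[C@@H](c3c(OCc5ccccc5)cc(OCc5ccccc5)c4c3O[C@H](c3cc(OCc5ccccc5)c(OCc5ccccc5)c(OCc5ccccc5)c3)[C@@H](OCc3ccccc3)C4)c2ccc(OCc5ccccc5)cc2O1
F3 | step 7 | (4S)-7-(benzyloxy)-4-(hexa-O-benzylgallocatechin-8-yl)-3,4-dihydrocoumarin | O=C1C[C@H](c3c(OCc5ccccc5)cc(OCc5ccccc5)c4c3O[C@H](c3cc(OCc5ccccc5)c(OCc5ccccc5)c(OCc5ccccc5)c3)[C@@H](OCc3ccccc3)C4)c2ccc(OCc5ccccc5)cc2O1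
F4 | step 10 | (3R)-1-[4-(benzyloxy)phenyl]-3-[4-(benzyloxy)-2-hydroxyphenyl]-3-(hexa-O-benzylgallocatechin-8-yl)propan-1-ol (carbinol epimers) | OC(c1ccc(OCc2ccccc2)cc1)C[C@@H](c1c(OCc3ccccc3)cc(OCc3ccccc3)c2c1O[C@H](c1cc(OCc3ccccc3)c(OCc3ccccc3)c(OCc3ccccc3)c1)[C@@H](OCc1ccccc1)C2)c1ccc(OCc2ccccc2)cc1O
F5 | step 10 | (3R)-1-[4-(benzyloxy)phenyl]-3-[4-(benzyloxy)-2-hydroxyphenyl]-3-(hexa-O-benzylgallocatechin-8-yl)propan-1-one | O=C(c1ccc(OCc2ccccc2)cc1)C[C@@H](c1c(OCc3ccccc3)cc(OCc3ccccc3)c2c1O[C@H](c1cc(OCc3ccccc3)c(OCc3ccccc3)c(OCc3ccccc3)c1)[C@@H](OCc1ccccc1)C2)c1ccc(OCc2ccccc2)cc1O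
F6 | step 10 | (1R,3R)-1-[4-(benzyloxy)phenyl]-3-[4-(benzyloxy)-2-hydroxyphenyl]-3-(hexa-O-benzylgallocatechin-8-yl)propan-1-ol | O[C@@H](c1ccc(OCc2ccccc2)cc1)C[C@@H](c1c(OCc3ccccc3)cc(OCc3ccccc3)c2c1O[C@H](c1cc(OCc3ccccc3)c(OCc3ccccc3)c(OCc3ccccc3)c1)[C@@H](OCc1ccccc1)C2)c1ccc(OCc2ccccc2)cc1O
F7 | step 6 | hexa-O-benzylgallocatechin-8-carbaldehyde | O=Cc1c(OCc3ccccc3)cc(OCc3ccccc3)c2c1O[C@H](c1cc(OCc3ccccc3)c(OCc3ccccc3)c(OCc3ccccc3)c1)[C@@H](OCc1ccccc1)C2
F8 | step 6 | ethyl (E)-3-(hexa-O-benzylgallocatechin-8-yl)prop-2-enoate | CCOC(=O)/C=C/c1c(OCc3ccccc3)cc(OCc3ccccc3)c2c1O[C@H](c1cc(OCc3ccccc3)c(OCc3ccccc3)c(OCc3ccccc3)c1)[C@@H](OCc1ccccc1)C2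
F9 | step 6 | (E)-3-(hexa-O-benzylgallocatechin-8-yl)prop-2-en-1-ol | OC/C=C/c1c(OCc3ccccc3)cc(OCc3ccccc3)c2c1O[C@H](c1cc(OCc3ccccc3)c(OCc3ccccc3)c(OCc3ccccc3)c1)[C@@H](OCc1ccccc1)C2
F10 | step 1 | (2R,3R)-7-(benzyloxy)-3,5-dihydroxy-2-[3,4,5-tris(benzyloxy)phenyl]chroman-4-one | O=C1c2c(O)cc(OCc3ccccc3)cc2O[C@H](c2cc(OCc3ccccc3)c(OCc3ccccc3)c(OCc3ccccc3)c2)[C@H]1O
F11 | step 1 | (2R,3S,4R)-7-(benzyloxy)-2-[3,4,5-tris(benzyloxy)phenyl]chromane-3,4,5-triol (main epimer) | O[C@@H]1c2c(O)cc(OCc3ccccc3)cc2O[C@H](c2cc(OCc3ccccc3)c(OCc3ccccc3)c(OCc3ccccc3)c2)[C@H]1O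
F12 | step 1 | (2R,3S)-7-(benzyloxy)-2-[3,4,5-tris(benzyloxy)phenyl]chromane-3,5-diol | c1c(OCc3ccccc3)cc(O)c2c1O[C@H](c1cc(OCc3ccccc3)c(OCc3ccccc3)c(OCc3ccccc3)c1)[C@@H](O)C2
F0 | step 11 | none | none
A1 | alternative 1 | hepta-O-benzyl 3'-O-acetyl derivative of the target | C(c1ccccc1)Oc1ccc([C@@H]2C[C@@H](c3c(OCc5ccccc5)cc(OCc5ccccc5)c4c3O[C@H](c3cc(OCc5ccccc5)c(OCc5ccccc5)c(OCc5ccccc5)c3)[C@@H](OC(C)=O)C4)c3ccc(OCc4ccccc4)cc3O2)cc1
A2 | alternative 1 | (2S,4R)-7-(benzyloxy)-2-[4-(benzyloxy)phenyl]-4-[4,6-bis(benzyloxy)-2-hydroxy-3-(hydroxymethyl)phenyl]chromane | C(c1ccccc1)Oc1ccc([C@@H]2C[C@@H](c3c(OCc4ccccc4)cc(OCc4ccccc4)c(CO)c3O)c3ccc(OCc4ccccc4)cc3O2)cc1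
A3 | alternative 1 | ortho-quinone methide of ring D derived from A2 by loss of water | C(c1ccccc1)Oc1ccc([C@@H]2C[C@@H](C3=C(OCc4ccccc4)C=C(OCc4ccccc4)C(=C)C3=O)c3ccc(OCc4ccccc4)cc3O2)cc1
A4 | alternative 1 | (E)-2-[3,4,5-tris(benzyloxy)phenyl]vinyl acetate | CC(=O)O/C=C/c1cc(OCc2ccccc2)c(OCc2ccccc2)c(OCc2ccccc2)c1
A5 | alternative 2 | (4R)-7-(benzyloxy)-4-(hexa-O-benzylgallocatechin-8-yl)-3,4-dihydrocoumarin | O=C1C[C@@H](c3c(OCc5ccccc5)cc(OCc5ccccc5)c4c3O[C@H](c3cc(OCc5ccccc5)c(OCc5ccccc5)c(OCc5ccccc5)c3)[C@@H](OCc3ccccc3)C4)c2ccc(OCc5ccccc5)cc2O1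
A6 | alternative 2 | (3R)-6-(benzyloxy)-3-(hexa-O-benzylgallocatechin-8-yl)indan-1-one | O=C1C[C@@H](c3c(OCc5ccccc5)cc(OCc5ccccc5)c4c3O[C@H](c3cc(OCc5ccccc5)c(OCc5ccccc5)c(OCc5ccccc5)c3)[C@@H](OCc3ccccc3)C4)c2ccc(OCc5ccccc5)cc12
A7 | alternative 3 | hepta-O-benzyl ether of the target with free C3' hydroxyl | C(c1ccccc1)Oc1ccc([C@@H]2C[C@@H](c3c(OCc5ccccc5)cc(OCc5ccccc5)c4c3O[C@H](c3cc(OCc5ccccc5)c(OCc5ccccc5)c(OCc5ccccc5)c3)[C@@H](O)C4)c3ccc(OCc4ccccc4)cc3O2)cc1
A8 | alternative 3 | (2S,4R)-7-(benzyloxy)-2-[4-(benzyloxy)phenyl]-4-[2,4-bis(benzyloxy)-6-{(1R)-[(2S)-oxiran-2-yl][3,4,5-tris(benzyloxy)phenyl]methoxy}phenyl]chromane | C(c1ccccc1)Oc1ccc([C@@H]2C[C@@H](c3c(OCc5ccccc5)cc(OCc5ccccc5)cc3O[C@H](c3cc(OCc5ccccc5)c(OCc5ccccc5)c(OCc5ccccc5)c3)[C@@H]3CO3)c3ccc(OCc4ccccc4)cc3O2)cc1
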